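## The problem

The target **23** is 3-(4-hydroxyphenyl)-5-methoxy-4,7-diphenyl-1-benzofuran-2,6-dione. A γ-lactone (O1, C2, C3, C3a, C7a) is fused to a six-membered carbocycle that is a quinone methide, not a benzene ring: C3=C3a, C4=C5 and C7=C7a are double bonds and C6 is a ketone. Every carbon of that ring is substituted (phenyl at C4 and C7, methoxy at C5, carbonyl at C6, O1 at C7a, C3 at C3a), so six positions must be placed without ambiguity, and the C3 aryl and C4 phenyl groups crowd each other across the ring fusion. The target has no stereocentre. The only one met on the way, C3 of the saturated lactone **20**, is racemic and vanishes when C3 becomes trigonal, so nothing has to be controlled. The quinone methide (electrophilic at C3, reducible), the base-labile lactone and the acidic, autoxidisable C3–H of the reduced lactone tolerate little, so the final oxidation level belongs at the end. The vicinal oxygens at C5 and C6 must end differently (methyl ether and carbonyl), although they are most cheaply drawn from one symmetric catechol diether. The enabling feature is the lactone carbonyl C2 between O1 and the aryl-bearing C3: with one more carbon between O1 and C2 the ring is a 4-aryl-3-hydroxycoumarin, the enol of an α-keto lactone, and that carbon can be expelled as CO2.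

## Retrosynthesis

Benzofuran numbering is used for **20**–**23**; O4' is the para oxygen of the C3 aryl group.

**23 ⇒ 21 ⇒ 20 (O6–CH3 and the C3–H/O4'–H pair).** The quinone methide is made last. Oxidising a free C6 phenol would be the obvious way, but it would require an unsymmetrical catechol diether from the first step. Instead both ring oxygens stay methyl ethers and the oxidation is routed through the free phenol on the C3 aryl group: dehydrogenation of **20** gives the isomeric quinone methide **21**. In the carbenium ion derived from **21** the charge reaches O6 (para to C3a) but never O5 (meta), so only the O6 methyl can be lost. The forward step must remove exactly that methyl and leave the lactone intact.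

**20 ⇒ 17 (key disconnection).** In the forward sense the O1–C2 and C2–C3 bonds of coumarin **17** are broken, C2 leaves as CO2, and O1 is joined to the former C3. The neighbouring cuts (α-arylation of a benzofuranone at C3, or Friedel–Crafts attachment of an arylacetic unit at C3a) all make a C–C bond at the most crowded site of a hexasubstituted ring. The ring contraction makes none. **17** is one carbon larger but is reachable by an aldol closure. The forward reaction must oxidise an α-keto acid in the presence of electron-rich phenols.

**17 ⇒ 16 ⇒ 13 + 14 (C3=C4 and O1–C2 of the coumarin).** The pyranone is cut into the 2-hydroxybenzophenone **13** and (benzyloxy)acetyl chloride **14**. A benzyl ether is chosen for the C3 oxygen: an acetate would migrate between the oxygens during the aldol, and a methyl enol ether could not be removed beside the ring methyl ethers. The same group protects O4', so one hydrogenolysis of **16** frees both hydroxyls of **17**. The forward reaction is an intramolecular aldol condensation onto a hindered diaryl ketone that has no α-hydrogen.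

**13 ⇒ 9 + 10 (aryl–carbonyl bond ortho to the phenol oxygen).** A Fries rearrangement of an aroyl ester of **8** would make the same bond, but a strong Lewis acid threatens the vicinal methyl ethers and the acylium ion could attack the pendant phenyl rings. Directed ortho-metalation of the methoxymethyl ether **9** has only one ring hydrogen to take, and the aryllithium **11** adds once to nitrile **10**. The acid that hydrolyses the ketimine also removes the acetal.

**9 ⇒ 8 ⇒ 7 ⇒ 6 (C–O at the future C7a).** The phenol oxygen is traced back through bromide **7** to a C–H of terphenyl **6**. The two ring hydrogens of **6** are equivalent by symmetry and each is para to a methoxy group, so one bromination fixes the whole substitution pattern. The forward steps must keep substitution on the central ring.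

**6 ⇒ 3 + 4 ⇒ 1 (both aryl–aryl bonds).** Both phenyl groups come from phenylboronic acid **4** and diiodide **3**, which twofold ortho-lithiation of veratrole **1** delivers in one operation. Each C–I bond has a single ortho substituent, so the coupling is undemanding, and the symmetry of **1** is used twice.

## Roads not taken

**Alternative 1: cyclobutenone ring expansion to the oxygenated arene.** The cut is the C3a–C7a bond of the carbocycle. Heating 4-methoxy-2-phenyl-4-(1-phenylethenyl)-3-(propan-2-yloxy)cyclobut-2-en-1-one A1 would open it to a dienylketene, whose 6π closure and enolisation give 4-methoxy-2,5-diphenyl-3-(propan-2-yloxy)phenol A2.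
- Merits: the regiochemistry is set by connectivity, not by electrophilic substitution, and the two vicinal oxygens are differentiated from the start (isopropyl against methyl). A2 could therefore be carried to a free C6 phenol and oxidised directly, with no selective demethylation. In this respect it is better than the chosen plan.
- Weak points: A1 needs several sequential organolithium additions and an O-methylation of a tertiary alkoxide on a four-membered ring, and the thermolysis builds only the arene. A2 is the counterpart of phenol **8**, so the ketone, the lactone and the crowded C3 centre are all still to be made.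
- Comparison: the chosen plan reaches **8** in four steps from a commodity arene, using one symmetry-enabled dilithiation and one double coupling, and it differentiates O5 from O6 at the end through conjugation instead of through protecting groups.

**Alternative 2: late twofold Suzuki arylation at C4 and C7.** The cuts are the two aryl–aryl bonds. The dibromide 4-(4,7-dibromo-5,6-dimethoxy-2-oxo-2,3-dihydro-1-benzofuran-3-yl)phenyl 2,2-dimethylpropanoate A3 would be coupled with two equivalents of **4** under Pd(OAc)2 and a bulky phosphine to give 4-(5,6-dimethoxy-2-oxo-4,7-diphenyl-2,3-dihydro-1-benzofuran-3-yl)phenyl 2,2-dimethylpropanoate A4.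
- Merits: the lactone is built on a less crowded ring, and the aryl groups can be varied at the end, which the chosen plan cannot offer.
- Weak points: both C–Br bonds are flanked on both sides (C4 by C3a and the C5 methoxy, C7 by the C6 methoxy and C7a–O). The basic coupling medium meets an acidic C3–H, whose enolate is oxidisable and is itself a partner for palladium-catalysed α-arylation, and a lactone and an aryl ester that open in base. A3 also still needs a fully substituted arene with defined bromine positions.
- Comparison: the chosen plan couples at the outset on an unhindered diiodide, where nothing else can react, and never exposes the lactone to palladium and base.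

**Alternative 3: anodic o-quinone lactonisation closing O1–C7a.** The cut is the O1–C7a bond. Anodic oxidation of 2-(3,4-dihydroxy-2,5-diphenylphenyl)-2-(4-hydroxyphenyl)acetic acid A5 would give the o-quinone; the carboxylate adds at the only unsubstituted ring carbon, and further oxidation gives 5-hydroxy-3-(4-hydroxyphenyl)-4,7-diphenyl-1-benzofuran-2,6-dione A6.
- Merits: lactone and quinone methide oxidation level arrive in one reagent-free operation, and no demethylation is needed. The end is shorter than in the chosen plan.
- Weak points: A6 must then be methylated at O5 alone, while its O4' hydroxyl is a vinylogous acid of comparable or greater acidity. A free phenol and a catechol are both exposed at the anode. A5 still contains the hindered aryl–CH(aryl) bond, so the hardest bond is not addressed.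
- Comparison: the chosen plan has the O5 methyl in place from **1**, makes the hindered bond by an organolithium addition, and adjusts the oxidation level with stoichiometric reagents on a substrate whose only free phenol is the one that is needed.

Key step: step 9

Assumption: the target is taken as the 6-oxo/4'-hydroxy tautomer of its SMILES. This should be the more stable proton tautomer, because only the ring-fused quinone methide can be planar.

## Route

Step 1
Reactants: 1 veratrole (1,2-dimethoxybenzene)
Product: 3 1,4-diiodo-2,3-dimethoxybenzene, via 3,6-dilithioveratrole 2 (not isolated)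
Conditions: n-BuLi (3 equiv), TMEDA (3 equiv), Et2O, 0 °C to reflux; then I2, THF, −78 °C to rt
Reagents that add atoms: iodine, II
Why: Twofold directed ortho-metalation: each methoxy group directs lithiation to its free ortho position, and the TMEDA-assisted second lithiation of veratrole at C6 is established; iodinolysis of both C–Li bonds should give the 3,6-diiodide.

Step 2
Reactants: 3 1,4-diiodo-2,3-dimethoxybenzene; 4 phenylboronic acid
Product: 6 2,3-dimethoxy-1,4-diphenylbenzene, via 4-iodo-2,3-dimethoxybiphenyl 5 (not isolated)
Conditions: 4 (2.5 equiv), Pd(PPh3)4 (5 mol %), K2CO3, toluene/EtOH/H2O, 90 °C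
Reagents that add atoms: none
Why: Twofold Suzuki–Miyaura coupling with a zerovalent palladium catalyst; each C–I bond has only one ortho substituent and the two sites are equivalent, so no selectivity is required.

Step 3
Reactants: 6 2,3-dimethoxy-1,4-diphenylbenzene
Product: 7 1-bromo-3,4-dimethoxy-2,5-diphenylbenzene
Conditions: NBS (1.05 equiv), MeCN, 0 °C to rt
Reagents that add atoms: N-bromosuccinimide, O=C1CCC(=O)N1Br
Why: Electrophilic aromatic bromination para to a methoxy group; the two ring hydrogens of the central ring are equivalent by symmetry, this is the only oxygen-activated ring, and the first bromine deactivates it towards a second.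

Step 4
Reactants: 7 1-bromo-3,4-dimethoxy-2,5-diphenylbenzene
Product: 8 3,4-dimethoxy-2,5-diphenylphenol
Conditions: Pd2(dba)3 (2 mol %), tBuXPhos (8 mol %), KOH (3 equiv), 1,4-dioxane/H2O, 100 °C
Reagents that add atoms: potassium hydroxide, [K+].[OH-]
Why: Palladium-catalysed hydroxylation of an aryl bromide with hydroxide (Buchwald–Hartwig-type C–O coupling); the bulky biaryl phosphine favours C–O reductive elimination at the mono-ortho-substituted carbon and suppresses diaryl ether formation.

Step 5
Reactants: 8 3,4-dimethoxy-2,5-diphenylphenol
Product: 9 3,4-dimethoxy-1-(methoxymethoxy)-2,5-diphenylbenzene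
Conditions: MOMCl, iPr2NEt, CH2Cl2, 0 °C to rt
Reagents that add atoms: chloromethyl methyl ether, COCCl
Why: O-alkylation of the phenol to the methoxymethyl ether, which is stable to organolithiums and is the strongest ortho-directing group in the molecule.

Step 6
Reactants: 9 3,4-dimethoxy-1-(methoxymethoxy)-2,5-diphenylbenzene; 10 4-(benzyloxy)benzonitrile
Product: 13 [4-(benzyloxy)phenyl](2-hydroxy-4,5-dimethoxy-3,6-diphenylphenyl)methanone, via ortho-lithiated MOM ether 11 (not isolated), via lithium ketimide 12 (not isolated)
Conditions: n-BuLi (1.1 equiv), TMEDA, THF, 0 °C; 10 (1.1 equiv), −78 °C to rt; then 3 M HCl, THF/MeOH, 60 °C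
Reagents that add atoms: water, O
Why: Directed ortho-metalation puts lithium on the only remaining ring hydrogen, and the aryllithium adds once to the nitrile because the lithium ketimide is not electrophilic. Aqueous acid then hydrolyses the ketimine and cleaves the acetal in the same operation, while the benzyl ether and the methyl ethers are stable.

Step 7
Reactants: 13 [4-(benzyloxy)phenyl](2-hydroxy-4,5-dimethoxy-3,6-diphenylphenyl)methanone; 14 (benzyloxy)acetyl chloride
Product: 16 3-(benzyloxy)-4-[4-(benzyloxy)phenyl]-6,7-dimethoxy-5,8-diphenyl-2H-chromen-2-one, via aryl benzyloxyacetate 15 (not isolated)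
Conditions: 14 (1.5 equiv), Et3N, DMAP (cat.), MeCN, 0 °C to rt; then DBU, 80 °C
Reagents that add atoms: none
Why: O-acylation of the phenol followed by base-mediated intramolecular aldol condensation (Kostanecki-type coumarin synthesis from a 2-acyloxybenzophenone): the α-alkoxy ester enolate closes 6-exo-trig onto the diaryl ketone, which cannot enolise, and E1cB loss of water gives the conjugated lactone. Intramolecularity should offset the hindrance at the ketone.

Step 8
Reactants: 16 3-(benzyloxy)-4-[4-(benzyloxy)phenyl]-6,7-dimethoxy-5,8-diphenyl-2H-chromen-2-one
Product: 17 3-hydroxy-4-(4-hydroxyphenyl)-6,7-dimethoxy-5,8-diphenyl-2H-chromen-2-one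
Conditions: H2 (1 atm), 10% Pd/C, EtOAc/MeOH, rt
Reagents that add atoms: none
Why: Hydrogenolysis of the benzyl aryl ether and the benzyl enol ether; the tetrasubstituted, doubly flanked C3=C4 bond and the methyl ethers should be inert at 1 atm.

Step 9
Reactants: 17 3-hydroxy-4-(4-hydroxyphenyl)-6,7-dimethoxy-5,8-diphenyl-2H-chromen-2-one
Product: 20 3-(4-hydroxyphenyl)-5,6-dimethoxy-4,7-diphenyl-1-benzofuran-2(3H)-one (racemic), via diarylpyruvic acid 18 (not isolated), via diarylacetic acid 19 (not isolated)
Conditions: NaOH (1 M aq, 5 equiv), H2O2 (30%, 1.2 equiv), THF/H2O, 0 °C to rt, N2; then 2 M HCl to pH 1, 50 °C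
Reagents that add atoms: hydrogen peroxide, OO
Why: Hydroxide opens the lactone of 17 at C2 and the freed enol ketonises to the diarylpyruvate 18 (present as its sodium salt); hydroperoxide anion adds to the ketone carbon (the former C3) and the adduct fragments, expelling the former C2 as carbonate and leaving the diarylacetate 19. This is the classical alkaline hydrogen peroxide oxidative decarboxylation of α-keto acids, known for arylpyruvic acids including 2-hydroxyphenylpyruvic acid (the ring-opened form of 3-hydroxycoumarin), applied here to a 3,3-diaryl case. On acidification the phenol oxygen O1 attacks the carboxyl carbon and the five-membered lactone closes by a 5-exo-trig acyl substitution, favoured because acid and phenol are held ortho on a fully substituted ring. The one new stereocentre, C3, arises by unselective protonation and is racemic; no control is wanted, since C3 becomes trigonal in step 10. The step needs chemoselectivity for the keto acid over the electron-rich phenolates and over the enolate carbon: the nucleophilic peroxide anion attacks only the electrophilic ketone, and near-stoichiometric peroxide at 0 °C under nitrogen limits electrophilic oxidation. Because the C6 oxygen is a methyl ether, the ring carries no free para-hydroxybenzyl unit that air or peroxide could take to a quinone. No carbon–carbon bond is made at the congested C3a–C3 junction, which step 6 has already put in place.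

Step 10
Reactants: 20 3-(4-hydroxyphenyl)-5,6-dimethoxy-4,7-diphenyl-1-benzofuran-2(3H)-one (racemic)
Product: 21 5,6-dimethoxy-3-(4-oxocyclohexa-2,5-dien-1-ylidene)-4,7-diphenyl-1-benzofuran-2(3H)-one
Conditions: DDQ (1.05 equiv), CH2Cl2, rt
Reagents that add atoms: none
Why: DDQ dehydrogenation of a 4-hydroxyphenyl-substituted diarylmethane C–H to the p-quinone methide (fuchsone-type oxidation): hydride leaves the doubly benzylic C3 and the phenol loses its proton. The product has no further abstractable hydrogen.

Step 11
Reactants: 21 5,6-dimethoxy-3-(4-oxocyclohexa-2,5-dien-1-ylidene)-4,7-diphenyl-1-benzofuran-2(3H)-one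
Product: 23 3-(4-hydroxyphenyl)-5-methoxy-4,7-diphenyl-1-benzofuran-2,6-dione, via C3 bromo lactone 22 (not isolated)
Conditions: HBr (33% in AcOH, 2 equiv), CH2Cl2, 0 to 40 °C; H2O work-up
Reagents that add atoms: none
Why: HBr adds 1,6 to the quinone methide to give the tertiary bromide 22, which ionises to a diarylcarbenium ion whose charge is shared with O6 through the para position of the fused ring; bromide then removes the O6 methyl by SN2 attack on this oxocarbenium form, as in the classical formation of fuchsones from p-methoxytrityl halides with loss of methyl halide. The C5 methoxy group is meta to C3a and never conjugated with the cation, so it should survive, and the neutral product is the C6 ketone/4'-phenol tautomer.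

## Compound list

1 | veratrole (1,2-dimethoxybenzene) | COc1ccccc1OC | starting material
2 | 3,6-dilithio-1,2-dimethoxybenzene | COc1c([Li])ccc([Li])c1OC | intermediate (not isolated)
3 | 1,4-diiodo-2,3-dimethoxybenzene | COc1c(I)ccc(I)c1OC | intermediate
4 | phenylboronic acid | OB(O)c1ccccc1 | starting material
5 | 4-iodo-2,3-dimethoxy-1,1'-biphenyl | COc1c(I)ccc(-c2ccccc2)c1OC | intermediate (not isolated)
6 | 2,3-dimethoxy-1,4-diphenylbenzene | COc1c(-c2ccccc2)ccc(-c2ccccc2)c1OC | intermediate
7 | 1-bromo-3,4-dimethoxy-2,5-diphenylbenzene | COc1c(OC)c(-c2ccccc2)c(Br)cc1-c1ccccc1 | intermediate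
8 | 3,4-dimethoxy-2,5-diphenylphenol | COc1c(OC)c(-c2ccccc2)c(O)cc1-c1ccccc1 | intermediate
9 | 3,4-dimethoxy-1-(methoxymethoxy)-2,5-diphenylbenzene | COCOc1cc(-c2ccccc2)c(OC)c(OC)c1-c1ccccc1 | intermediate
10 | 4-(benzyloxy)benzonitrile | N#Cc1ccc(OCc2ccccc2)cc1 | starting material
11 | [4,5-dimethoxy-2-(methoxymethoxy)-3,6-diphenylphenyl]lithium | COCOc1c([Li])c(-c2ccccc2)c(OC)c(OC)c1-c1ccccc1 | intermediate (not isolated)
12 | N-lithio-1-[4-(benzyloxy)phenyl]-1-[4,5-dimethoxy-2-(methoxymethoxy)-3,6-diphenylphenyl]methanimine | COCOc1c(C(=N[Li])c2ccc(OCc3ccccc3)cc2)c(-c2ccccc2)c(OC)c(OC)c1-c1ccccc1 | intermediate (not isolated)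
13 | [4-(benzyloxy)phenyl](2-hydroxy-4,5-dimethoxy-3,6-diphenylphenyl)methanone | COc1c(OC)c(-c2ccccc2)c(C(=O)c2ccc(OCc3ccccc3)cc2)c(O)c1-c1ccccc1 | intermediate
14 | (benzyloxy)acetyl chloride | O=C(Cl)COCc1ccccc1 | starting material
15 | 2-[4-(benzyloxy)benzoyl]-4,5-dimethoxy-3,6-diphenylphenyl (benzyloxy)acetate | COc1c(OC)c(-c2ccccc2)c(C(=O)c2ccc(OCc3ccccc3)cc2)c(OC(=O)COCc2ccccc2)c1-c1ccccc1 | intermediate (not isolated)
16 | 3-(benzyloxy)-4-[4-(benzyloxy)phenyl]-6,7-dimethoxy-5,8-diphenyl-2H-chromen-2-one | COc1c(OC)c(-c2ccccc2)c2OC(=O)C(OCc3ccccc3)=C(c3ccc(OCc4ccccc4)cc3)c2c1-c1ccccc1 | intermediate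
17 | 3-hydroxy-4-(4-hydroxyphenyl)-6,7-dimethoxy-5,8-diphenyl-2H-chromen-2-one | COc1c(OC)c(-c2ccccc2)c2OC(=O)C(O)=C(c3ccc(O)cc3)c2c1-c1ccccc1 | intermediate
18 | 3-(2-hydroxy-4,5-dimethoxy-3,6-diphenylphenyl)-3-(4-hydroxyphenyl)-2-oxopropanoic acid (racemic; present as its sodium salt) | COc1c(OC)c(-c2ccccc2)c(C(c2ccc(O)cc2)C(=O)C(=O)O)c(O)c1-c1ccccc1 | intermediate (not isolated)
19 | 2-(2-hydroxy-4,5-dimethoxy-3,6-diphenylphenyl)-2-(4-hydroxyphenyl)acetic acid (racemic; present as its sodium salt until acidification) | COc1c(OC)c(-c2ccccc2)c(C(c2ccc(O)cc2)C(=O)O)c(O)c1-c1ccccc1 | intermediate (not isolated)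
20 | 3-(4-hydroxyphenyl)-5,6-dimethoxy-4,7-diphenyl-1-benzofuran-2(3H)-one (racemic) | COc1c(OC)c(-c2ccccc2)c2OC(=O)C(c3ccc(O)cc3)c2c1-c1ccccc1 | intermediate
21 | 5,6-dimethoxy-3-(4-oxocyclohexa-2,5-dien-1-ylidene)-4,7-diphenyl-1-benzofuran-2(3H)-one | COc1c(OC)c(-c2ccccc2)c2OC(=O)C(=C3C=CC(=O)C=C3)c2c1-c1ccccc1 | intermediate
22 | 3-bromo-3-(4-hydroxyphenyl)-5,6-dimethoxy-4,7-diphenyl-1-benzofuran-2(3H)-one (racemic) | COc1c(OC)c(-c2ccccc2)c2OC(=O)C(Br)(c3ccc(O)cc3)c2c1-c1ccccc1 | intermediate (not isolated)
23 | 3-(4-hydroxyphenyl)-5-methoxy-4,7-diphenyl-1-benzofuran-2,6-dione (no stereocentre) | COC1=C(c2ccccc2)C2=C(c3ccc(O)cc3)C(=O)OC2=C(c2ccccc2)C1=O | target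

## Step count and least certain steps

Total steps: 11. Longest linear sequence: 11 steps, from 1 to 23.

**Step 9 (key step).** The most likely failure is over-oxidation. Peroxide or adventitious oxygen may attack the electron-rich enolate carbon of ring-opened 17 and lead by C–C cleavage to the diaryl ketone. Alternatively the hindered enol may ketonise so slowly that the peroxide adduct is never formed. The fallback removes the same carbon without an oxidant. It sets out from 17: hydroxylamine in aqueous NaOH should open the lactone and give 2-(hydroxyimino)-3-(2-hydroxy-4,5-dimethoxy-3,6-diphenylphenyl)-3-(4-hydroxyphenyl)propanoic acid F1. Warming its sodium salt in acetic anhydride should bring about the known decarboxylative dehydration of α-oximino acids to nitriles, with acetylation of both phenols, to give 2-[2-(acetyloxy)-4,5-dimethoxy-3,6-diphenylphenyl]-2-[4-(acetyloxy)phenyl]acetonitrile F2. HCl in aqueous acetic acid at reflux should then remove the acetates, hydrolyse the nitrile and close the lactone, returning to the route at 20. The same carbon leaves as CO2 and the same O1–carbonyl bond closes the ring.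

**Step 11.** The most likely failure is slow dealkylation: the lactone carbonyl destabilises the carbenium ion, so 22 may ionise only to a small extent, and heating to compensate invites cleavage of the C5 ether or degradation of the lactone. The fallback reverses the polarity and needs no cation. It sets out from 21: LiI in pyridine at 80–110 °C should attack the O6 methyl of the neutral, phenylogous methyl ester by SN2, as in the LiI cleavage of methyl esters. The leaving group is the delocalised anion, lithium 4-(5-methoxy-2,6-dioxo-4,7-diphenyl-2,6-dihydro-1-benzofuran-3-yl)phenolate F3. Acidification with dilute HCl returns to the route at 23.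

**Step 7.** The most likely failure is loss of the hindered phenoxide from ester 15 under base (ketene formation by E1cB, or acyl transfer), together with retro-aldol outrunning dehydration, so that 13 is returned. The fallback separates the two events. It sets out from 13: acylation with 14 under Et3N and DMAP alone allows ester 15 to be isolated. LiN(SiMe3)2 in THF at −78 °C then forms the enolate irreversibly, so the aldol closure is kinetic, giving 3-(benzyloxy)-4-[4-(benzyloxy)phenyl]-4-hydroxy-6,7-dimethoxy-5,8-diphenyl-3,4-dihydro-2H-chromen-2-one F4. Acid-catalysed E1 dehydration of this tertiary, doubly benzylic alcohol (TsOH, toluene, 80 °C) rejoins the route at 16.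

**Step 3.** The most likely failure is loss of site selectivity. Both methoxy groups are twisted out of conjugation by the flanking phenyl groups, so bromination at the para positions of the pendant phenyl rings, or a second bromination, may compete. The fallback brominates before the phenyl groups exist. It sets out from 3: NBS with catalytic H2SO4 in MeCN should substitute one of the two equivalent ring hydrogens to give 1-bromo-2,5-diiodo-3,4-dimethoxybenzene F5. An iodide-selective twofold Suzuki coupling with 4 (Pd(PPh3)4, K2CO3, 60–70 °C) exploits the much faster oxidative addition of C–I than of C–Br and returns to the route at 7.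

**Step 6.** The most likely failure is incomplete hydrolysis of the hindered, hydrogen-bonded ketimine, or sluggish addition of the doubly ortho-substituted aryllithium 11 to the nitrile. The fallback uses an aldehyde as the electrophile. It sets out from 9: lithiation as before and addition to 4-(benzyloxy)benzaldehyde should give [4-(benzyloxy)phenyl][4,5-dimethoxy-2-(methoxymethoxy)-3,6-diphenylphenyl]methanol F6. Oxidation with MnO2 in CH2Cl2 gives [4-(benzyloxy)phenyl][4,5-dimethoxy-2-(methoxymethoxy)-3,6-diphenylphenyl]methanone F7, and HCl in MeOH removes the acetal to return to the route at 13.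

## Further compounds

F1 | step 9 | 2-(hydroxyimino)-3-(2-hydroxy-4,5-dimethoxy-3,6-diphenylphenyl)-3-(4-hydroxyphenyl)propanoic acid (racemic, oxime geometry not defined) | COc1c(OC)c(-c2ccccc2)c(C(c2ccc(O)cc2)C(=NO)C(=O)O)c(O)c1-c1ccccc1
F2 | step 9 | 2-[2-(acetyloxy)-4,5-dimethoxy-3,6-diphenylphenyl]-2-[4-(acetyloxy)phenyl]acetonitrile (racemic) | COc1c(OC)c(-c2ccccc2)c(C(C#N)c2ccc(OC(C)=O)cc2)c(OC(C)=O)c1-c1ccccc1
F3 | step 11 | lithium 4-(5-methoxy-2,6-dioxo-4,7-diphenyl-2,6-dihydro-1-benzofuran-3-yl)phenolate | COC1=C(c2ccccc2)C2=C(c3ccc([O-])cc3)C(=O)OC2=C(c2ccccc2)C1=O.[Li+]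
F4 | step 7 | 3-(benzyloxy)-4-[4-(benzyloxy)phenyl]-4-hydroxy-6,7-dimethoxy-5,8-diphenyl-3,4-dihydro-2H-chromen-2-one (racemic, mixture of diastereomers) | COc1c(OC)c(-c2ccccc2)c2OC(=O)C(OCc3ccccc3)C(O)(c3ccc(OCc4ccccc4)cc3)c2c1-c1ccccc1
F5 | step 3 | 1-bromo-2,5-diiodo-3,4-dimethoxybenzene | COc1c(OC)c(I)c(Br)cc1I
F6 | step 6 | [4-(benzyloxy)phenyl][4,5-dimethoxy-2-(methoxymethoxy)-3,6-diphenylphenyl]methanol (racemic) | COCOc1c(C(O)c2ccc(OCc3ccccc3)cc2)c(-c2ccccc2)c(OC)c(OC)c1-c1ccccc1
F7 | step 6 | [4-(benzyloxy)phenyl][4,5-dimethoxy-2-(methoxymethoxy)-3,6-diphenylphenyl]methanone | COCOc1c(C(=O)c2ccc(OCc3ccccc3)cc2)c(-c2ccccc2)c(OC)c(OC)c1-c1ccccc1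
A1 | alternative 1 | 4-methoxy-2-phenyl-4-(1-phenylethenyl)-3-(propan-2-yloxy)cyclobut-2-en-1-one (racemic) | O=C1C(c2ccccc2)=C(OC(C)C)C1(OC)C(=C)c1ccccc1
A2 | alternative 1 | 4-methoxy-2,5-diphenyl-3-(propan-2-yloxy)phenol | Oc1cc(-c2ccccc2)c(OC)c(OC(C)C)c1-c1ccccc1
A3 | alternative 2 | 4-(4,7-dibromo-5,6-dimethoxy-2-oxo-2,3-dihydro-1-benzofuran-3-yl)phenyl 2,2-dimethylpropanoate (racemic) | COc1c(OC)c(Br)c2OC(=O)C(c3ccc(OC(=O)C(C)(C)C)cc3)c2c1Br
A4 | alternative 2 | 4-(5,6-dimethoxy-2-oxo-4,7-diphenyl-2,3-dihydro-1-benzofuran-3-yl)phenyl 2,2-dimethylpropanoate (racemic) | COc1c(OC)c(-c2ccccc2)c2OC(=O)C(c3ccc(OC(=O)C(C)(C)C)cc3)c2c1-c1ccccc1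
A5 | alternative 3 | 2-(3,4-dihydroxy-2,5-diphenylphenyl)-2-(4-hydroxyphenyl)acetic acid (racemic) | OC(=O)C(c1ccc(O)cc1)c1cc(-c2ccccc2)c(O)c(O)c1-c1ccccc1
A6 | alternative 3 | 5-hydroxy-3-(4-hydroxyphenyl)-4,7-diphenyl-1-benzofuran-2,6-dione | OC1=C(c2ccccc2)C2=C(c3ccc(O)cc3)C(=O)OC2=C(c2ccccc2)C1=O
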